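## Retrosynthetic overview

1. 16 ⇒ 15: the exocyclic methylene is a dehydrated tertiary α-ketol; the C1 oxygen is kept to the end because it steers the halogens.
2. 15 ⇒ 13 ⇒ 11 (key): C9–Cl comes from a C1–O–C9 bridged bromoether (NBS bromoetherification, then TiCl4 oxygen-to-chloride exchange with retention). The bridge forces Br onto the C10 face cis to C5, which a free bromochlorination of the ring B alkene is not expected to favour.
3. 11 ⇒ 9 ⇒ 8: methyl addition to the spiro ketone; ring B by ring-closing metathesis.
4. 8 ⇒ 6 ⇒ 5: the quaternary C6 by Pd-catalysed enantioselective allylation of a tetrasubstituted enolate made regiospecifically by conjugate addition to an exo-enone.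
5. Ring A is bought (2,2-dimethylcyclohexane-1,3-dione → 5). Ring order: ring A (given), ring B (metathesis), then the temporary oxygen bridge, which is cut again.

Assumption: the target locants (ring A = C1–C5, spiro atom C6, ring B = C7–C11) are used for all spiro intermediates; where C1 is a transient stereocentre both epimers are carried, because C1 becomes sp2 in the last step.

## Route

Step 1
Reactants: 1 2,2-dimethylcyclohexane-1,3-dione
Product: 2 3-bromo-2,2-dimethylcyclohex-3-en-1-one
Conditions: (PhO)3P, Br2, Et3N, CH2Cl2, −60 °C to reflux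
Reagents that add atoms: bromine, BrBr
Why: Ketone-to-vinyl-bromide conversion with the triphenyl phosphite–bromine reagent (halophosphonium activation of the carbonyl oxygen, then E2 loss of HBr); the two carbonyls of 1 are equivalent, enolization is only possible away from the quaternary carbon, and one equivalent stops at the mono-bromide because the remaining carbonyl of 2 is more hindered.

Step 2
Reactants: 2 3-bromo-2,2-dimethylcyclohex-3-en-1-one
Product: 3 1-bromo-6,6-dimethyl-5-methylidenecyclohex-1-ene
Conditions: Ph3PCH3Br, KOtBu, toluene, 0 to 80 °C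
Reagents that add atoms: methyltriphenylphosphonium bromide, C[P+](c1ccccc1)(c1ccccc1)c1ccccc1.[Br-]
Why: Wittig methylenation in hot toluene is the standard answer for α-quaternary ketones; the alkenyl bromide is inert to the ylide and no stereocentre is involved.

Step 3
Reactants: 3 1-bromo-6,6-dimethyl-5-methylidenecyclohex-1-ene
Product: 5 4-bromo-5,5-dimethyl-6-methylidenecyclohex-3-en-1-one, via allylic alcohol 4 (not isolated)
Conditions: SeO2 (0.5 equiv), t-BuOOH, CH2Cl2, rt; then Dess–Martin periodinane, CH2Cl2, 0 °C to rt
Reagents that add atoms: tert-butyl hydroperoxide, CC(C)(C)OO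
Why: Sharpless SeO2/t-BuOOH allylic hydroxylation (ene reaction then [2,3]-sigmatropic shift) attacks the electron-rich 1,1-disubstituted alkene, whose only allylic C–H bonds are at C1, and returns the exocyclic double bond; Dess–Martin oxidation of the crude alcohol then gives the α-methylene ketone.

Step 4
Reactants: 5 4-bromo-5,5-dimethyl-6-methylidenecyclohex-3-en-1-one
Product: 6 [4-bromo-3,3-dimethyl-2-(3-methylbut-3-en-1-yl)cyclohexa-1,4-dien-1-yl]oxy(trimethyl)silane
Conditions: CH2=C(CH3)CH2MgCl, CuBr·SMe2, Me3SiCl, THF, −78 °C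
Reagents that add atoms: 2-methylallylmagnesium chloride, C=C(C)C[Mg]Cl; chlorotrimethylsilane, C[Si](C)(C)Cl
Why: Organocopper conjugate addition with in situ silylation: the unsubstituted exocyclic carbon accepts the 2-methylallyl group and Me3SiCl traps the enolate, so the hindered tetrasubstituted enol ether toward C6 is obtained regiospecifically, which direct enolization (more acidic C2–H) could not deliver.

Step 5
Reactants: 6 [4-bromo-3,3-dimethyl-2-(3-methylbut-3-en-1-yl)cyclohexa-1,4-dien-1-yl]oxy(trimethyl)silane
Product: 8 (2R)-4-bromo-3,3-dimethyl-2-(3-methylbut-3-en-1-yl)-2-(prop-2-en-1-yl)cyclohex-4-en-1-one, via enolate anion 7 (not isolated)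
Conditions: diallyl carbonate, Pd2(dba)3 (5 mol %), (S)-(CF3)3-t-BuPHOX (12.5 mol %), Bu4N[Ph3SiF2] (35 mol %), THF, 25 °C
Reagents that add atoms: diallyl carbonate, C=CCOC(=O)OCC=C
Why: Tsuji–Trost-type asymmetric allylic alkylation of a silyl enol ether (Stoltz): fluoride frees the enolate without scrambling, allyl carbonate ionizes on zerovalent palladium much faster than the hindered C–Br bond inserts, and the (S)-PHOX ligand delivers allyl to the enolate face that gives (S)-2-allyl-2-methylcyclohexanone in the parent case, which by analogy corresponds here to (R)-8 with the C6 geometry of the target.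

Step 6
Reactants: 8 (2R)-4-bromo-3,3-dimethyl-2-(3-methylbut-3-en-1-yl)-2-(prop-2-en-1-yl)cyclohex-4-en-1-one
Product: 9 (6R)-4-bromo-5,5,9-trimethylspiro[5.5]undeca-3,8-dien-1-one
Conditions: second-generation Grubbs catalyst (H2IMes)(PCy3)Cl2Ru=CHPh (5 mol %), CH2Cl2, 40 °C
Reagents that add atoms: none
Why: Ring-closing olefin metathesis between the monosubstituted and the 1,1-disubstituted alkene gives the trisubstituted cyclohexene of ring B with loss of ethene; the alkenyl bromide does not take part and the quaternary stereocentre is untouched.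

Step 7
Reactants: 9 (6R)-4-bromo-5,5,9-trimethylspiro[5.5]undeca-3,8-dien-1-one
Product: 11 (6R)-4-bromo-1,5,5,9-tetramethylspiro[5.5]undeca-3,8-dien-1-ol (both C1 epimers), via cerium alkoxide 10 (not isolated)
Conditions: CH3Li, CeCl3, THF, −78 to 0 °C; aq NH4Cl
Reagents that add atoms: methyllithium, [Li]C
Why: Organocerium 1,2-addition (Imamoto conditions) adds methyl to the hindered, easily enolized ketone without deprotonating the allylic C2–H; the new C1 centre forms as both epimers, which is harmless because both can bridge in step 8 and C1 becomes sp2 in step 11.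

Step 8
Reactants: 11 (6R)-4-bromo-1,5,5,9-tetramethylspiro[5.5]undeca-3,8-dien-1-ol (both C1 epimers)
Product: 12 (6R,9S,10S)-4,10-dibromo-1,9-epoxy-1,5,5,9-tetramethylspiro[5.5]undec-3-ene (both C1 epimers)
Conditions: NBS, CH2Cl2, 0 °C, dark
Reagents that add atoms: N-bromosuccinimide, O=C1CCC(=O)N1Br
Why: Bromoetherification (halocyclization of the α-terpineol-to-cineole type): bromonium formation is reversible on both faces, but only the bromonium on the face opposite to C1 can be captured at the tertiary C9 by the C1 oxygen (Markovnikov, anti, through a boat of ring B), so bromine is forced onto the C10 face cis to C5 and oxygen onto the C9 face cis to C1.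

Step 9
Reactants: 12 (6R,9S,10S)-4,10-dibromo-1,9-epoxy-1,5,5,9-tetramethylspiro[5.5]undec-3-ene (both C1 epimers)
Product: 13 (6R,9S,10S)-4,10-dibromo-1,9-epoxy-1,5,5,9-tetramethylspiro[5.5]undec-3-en-2-one (both C1 epimers)
Conditions: Rh2(cap)4 (cap = caprolactamate, 1 mol %), t-BuOOH (5 equiv), K2CO3, CH2Cl2, rt
Reagents that add atoms: tert-butyl hydroperoxide, CC(C)(C)OO
Why: Radical allylic C–H oxidation with Rh2(cap)4/t-BuOOH (Doyle conditions): with ring B now saturated the only allylic methylene is C2 (C5 is quaternary), the delocalized radical is trapped at C2 away from the bromine-bearing carbon, and the method tolerates electron-poor alkenes, giving the β-bromo enone.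

Step 10
Reactants: 13 (6R,9S,10S)-4,10-dibromo-1,9-epoxy-1,5,5,9-tetramethylspiro[5.5]undec-3-en-2-one (both C1 epimers)
Product: 15 (6R,9S,10S)-4,10-dibromo-9-chloro-1-hydroxy-1,5,5,9-tetramethylspiro[5.5]undec-3-en-2-one (both C1 epimers), via titanium alkoxide 14 (not isolated)
Conditions: TiCl4 (2 equiv), CH2Cl2, −78 to −30 °C; then H2O
Reagents that add atoms: titanium tetrachloride, Cl[Ti](Cl)(Cl)Cl
Why: Proposed new method: TiCl4 chelated between the C2 ketone and the bridging oxygen ionizes the tertiary C9–O bond (the C1–O bond is α to the carbonyl and does not ionize), the C10 bromine, antiperiplanar to that bond in the bicycle, bridges to the bromonium ion, and chloride carried by the titanium-bound oxygen opens it at C9 anti to bromine, on the face the oxygen left, so C9 keeps its configuration (double inversion) and the trans Br/Cl pair results; the closest known reaction types are acid cleavage of cineole-type bridged tertiary ethers to tertiary chlorides and anchimerically assisted substitution with retention next to bromine.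

Step 11
Reactants: 15 (6R,9S,10S)-4,10-dibromo-9-chloro-1-hydroxy-1,5,5,9-tetramethylspiro[5.5]undec-3-en-2-one (both C1 epimers)
Product: 16 (6S,9S,10S)-4,10-dibromo-9-chloro-5,5,9-trimethyl-1-methylidenespiro[5.5]undec-3-en-2-one
Conditions: SOCl2, pyridine, CH2Cl2, −20 to 0 °C
Reagents that add atoms: none
Why: E2 dehydration of the tertiary alcohol through its chlorosulfite: the only β-hydrogens are on the C1 methyl (C6 is quaternary, C2 is a carbonyl), so the exocyclic methylene is the only possible alkene and both C1 epimers converge; the C6 descriptor changes from R to S only because the CIP ranks of C1 and C5 swap.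

## Compound list

1 | 2,2-dimethylcyclohexane-1,3-dione | CC1(C)C(=O)CCCC1=O | starting material
2 | 3-bromo-2,2-dimethylcyclohex-3-en-1-one (achiral) | CC1(C)C(=O)CCC=C1Br | intermediate
3 | 1-bromo-6,6-dimethyl-5-methylidenecyclohex-1-ene (achiral) | C=C1CCC=C(Br)C1(C)C | intermediate
4 | 4-bromo-5,5-dimethyl-6-methylidenecyclohex-3-en-1-ol (racemic allylic alcohol) | C=C1C(O)CC=C(Br)C1(C)C | intermediate
5 | 4-bromo-5,5-dimethyl-6-methylidenecyclohex-3-en-1-one (achiral exo-enone) | C=C1C(=O)CC=C(Br)C1(C)C | intermediate
6 | [4-bromo-3,3-dimethyl-2-(3-methylbut-3-en-1-yl)cyclohexa-1,4-dien-1-yl]oxy(trimethyl)silane (achiral) | C=C(C)CCC1=C(O[Si](C)(C)C)CC=C(Br)C1(C)C | intermediate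
7 | 4-bromo-3,3-dimethyl-2-(3-methylbut-3-en-1-yl)cyclohexa-1,4-dien-1-olate (enolate anion) | C=C(C)CCC1=C([O-])CC=C(Br)C1(C)C | intermediate
8 | (2R)-4-bromo-3,3-dimethyl-2-(3-methylbut-3-en-1-yl)-2-(prop-2-en-1-yl)cyclohex-4-en-1-one | O=C1CC=C(Br)C(C)(C)[C@]1(CC=C)CCC(C)=C | intermediate
9 | (6R)-4-bromo-5,5,9-trimethylspiro[5.5]undeca-3,8-dien-1-one | O=C1CC=C(Br)C(C)(C)[C@]12CCC(C)=CC2 | intermediate
10 | dichlorocerium alkoxide of 11 | CC1(O[Ce](Cl)Cl)CC=C(Br)C(C)(C)[C@]12CCC(C)=CC2 | intermediate
11 | (6R)-4-bromo-1,5,5,9-tetramethylspiro[5.5]undeca-3,8-dien-1-ol (both C1 epimers) | CC1(O)CC=C(Br)C(C)(C)[C@]12CCC(C)=CC2 | intermediate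
12 | (6R,9S,10S)-4,10-dibromo-1,9-epoxy-1,5,5,9-tetramethylspiro[5.5]undec-3-ene (both C1 epimers; oxygen bridges C1 and C9) | CC1(O3)CC=C(Br)C(C)(C)[C@]12CC[C@@]3(C)[C@@H](Br)C2 | intermediate
13 | (6R,9S,10S)-4,10-dibromo-1,9-epoxy-1,5,5,9-tetramethylspiro[5.5]undec-3-en-2-one (both C1 epimers) | CC1(O3)C(=O)C=C(Br)C(C)(C)[C@]12CC[C@@]3(C)[C@@H](Br)C2 | intermediate
14 | trichlorotitanium alkoxide of 15 | CC1(O[Ti](Cl)(Cl)Cl)C(=O)C=C(Br)C(C)(C)[C@]12CC[C@](C)(Cl)[C@@H](Br)C2 | intermediate
15 | (6R,9S,10S)-4,10-dibromo-9-chloro-1-hydroxy-1,5,5,9-tetramethylspiro[5.5]undec-3-en-2-one (both C1 epimers) | CC1(O)C(=O)C=C(Br)C(C)(C)[C@]12CC[C@](C)(Cl)[C@@H](Br)C2 | intermediate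
16 | (6S,9S,10S)-4,10-dibromo-9-chloro-5,5,9-trimethyl-1-methylidenespiro[5.5]undec-3-en-2-one (CNP0349926.1) | C=C1C(=O)C=C(Br)C(C)(C)[C@]12CC[C@](C)(Cl)[C@@H](Br)C2 | target

## Step count and risks

Total step count: 11. Longest linear sequence: 11 steps (1 → 16).

The three steps most likely to fail are 5, 9 and 10.

Step 5 (asymmetric allylation). The enolate is flanked by the gem-dimethyl carbon, the product has a more acidic C2–H that could quench it, and palladium could insert into the C–Br bond. The fallback sets out from exo-enone 5 and comes back at spiro ketone 9. A catalytic enantioselective spirocyclizing Diels–Alder reaction of 5 with isoprene, under a confined chiral imidodiphosphorimidate Brønsted acid, forms ring B and the C6 centre in one operation with para regiochemistry. It bypasses 6, 7 and 8 and makes no new compound (F0).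

Step 9 (allylic oxidation). The alkene is electron-poor and sits next to a quaternary ether carbon, so the oxidation may be slow. The fallback sets out from spiro ketone 9 and comes back at keto ether 13. The C2 oxygen is put in first by enolate hydroxylation (KN(SiMe3)2, then 2-(phenylsulfonyl)-3-phenyloxaziridine), giving the 2-hydroxy ketone F1. CH3Li/CeCl3 then gives the 1,2-diol F2. NBS closes the same C1–O–C9 bridge to the hydroxy bromoether F3. Dess–Martin oxidation of its allylic alcohol gives 13.

Step 10 (oxygen-to-chloride exchange with retention). Elimination from the C9 cation, attack on the wrong face, or Br/Cl exchange at the β-bromo enone could compete. The fallback sets out from tertiary alcohol 11 and comes back at chloro ketol 15. It uses an alkoxide-directed bromochlorination, modelled on the titanium-mediated bromochlorination of allylic alcohols. Alcohol 11 is converted into its titanium alkoxide with ClTi(OiPr)3 and treated with NBS, so that chloride is delivered from titanium on the C1 face while bromine enters from the opposite face. This gives the bromochloro alcohol F4. Its C2 methylene is then oxidized (Rh2(cap)4, t-BuOOH) to 15.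

Further compounds

F0 | step 5 | none | none
F1 | step 9 | (6R)-4-bromo-2-hydroxy-5,5,9-trimethylspiro[5.5]undeca-3,8-dien-1-one (both C2 epimers) | O=C1C(O)C=C(Br)C(C)(C)[C@]12CCC(C)=CC2
F2 | step 9 | (6R)-4-bromo-1,5,5,9-tetramethylspiro[5.5]undeca-3,8-diene-1,2-diol (C1 and C2 epimers) | CC1(O)C(O)C=C(Br)C(C)(C)[C@]12CCC(C)=CC2
F3 | step 9 | (6R,9S,10S)-4,10-dibromo-1,9-epoxy-1,5,5,9-tetramethylspiro[5.5]undec-3-en-2-ol (C1 and C2 epimers) | CC1(O3)C(O)C=C(Br)C(C)(C)[C@]12CC[C@@]3(C)[C@@H](Br)C2
F4 | step 10 | (6R,9S,10S)-4,10-dibromo-9-chloro-1,5,5,9-tetramethylspiro[5.5]undec-3-en-1-ol (both C1 epimers) | CC1(O)CC=C(Br)C(C)(C)[C@]12CC[C@](C)(Cl)[C@@H](Br)C2
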